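**Retrosynthetic overview**

- The strategy rests on the O-bridge between C1 and C4 (a tetrahydrofuran C1–C2–C3–C4–O spanning the ten-membered carbocycle) next to the C5=C6 enol-lactone alkene conjugated with the C7=C11 butenolide. This array is the isomer of a 4,5-epoxy-7(11)-en-6,12-olide that also carries a 1,10-epoxide.
- Last disconnections: the C8 glycidate ester and the C13 acetate; then the bridged core 31 back to diepoxide 29 (key step), and 29 back to trienolide 27 by double epoxidation.
- Butenolide from macrocyclic ketone 20 by ester-enolate aldol (C7–C11), lactonisation (O6–C12) and dehydration; ten-membered ring by chromium-mediated alkenyl–aldehyde closure of C5–C6.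
- Chain from (R)-glyceraldehyde acetonide (C6–C8), propargyl bromide (C9, C10, C1), a silylated C4 alkyne (C2–C5) and two carboalumination methyls (C14, C15).
- Ring order: carbocycle (step 11), γ-lactone (step 17), two oxiranes (step 19), tetrahydrofuran with loss of both oxiranes (step 20); the glycidate oxirane arrives intact (step 24).

Key step: step 20

Remark: atoms carry germacranolide numbers throughout (ring C1–C10, C11–C13 on C7, C14 on C10, C15 on C4), also in open-chain intermediates; TBS = tert-butyldimethylsilyl, TES = triethylsilyl, PMB = 4-methoxybenzyl.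
Remark: diepoxide 29 is made as the 6S epimer (H-6 anti to H-5), the epimer that outer-face epoxidation under allylic-strain control gives together with the 4R,5R oxirane; C6 is erased in step 20.
Remark: O13 is carried as a TBS ether and acetylated after the cascade, because an acetoxy group on C13 would be a second β-leaving group (from C11) of the same dienolate, and the silyl ether is what the aldol construction delivers.
Remark: compounds 1, 2, 7, 21 and 34 are taken as commercial.

**Route**

Step 1
Reactants: 1 (R)-2,2-dimethyl-1,3-dioxolane-4-carbaldehyde; 2 propargyl bromide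
Product: 3 (S)-1-[(R)-2,2-dimethyl-1,3-dioxolan-4-yl]but-3-yn-1-ol
Conditions: Zn dust, THF/sat. aq NH4Cl, 0 °C to rt
Reagents that add atoms: none
Why: Barbier-type propargylation in which the allenylzinc bromide formed in the flask adds through an SE2' transition state with Felkin–Anh (anti) facial selectivity from the dioxolane centre, which should set C8 as S.

Step 2
Reactants: 3 homopropargylic alcohol
Product: 4 tert-butyl{[(S)-1-[(R)-2,2-dimethyl-1,3-dioxolan-4-yl]but-3-yn-1-yl]oxy}dimethylsilane
Conditions: TBSCl, imidazole, DMF, rt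
Reagents that add atoms: tert-butyldimethylsilyl chloride, CC(C)(C)[Si](C)(C)Cl
Why: Imidazole-promoted silylation of a secondary alcohol; no stereocentre is touched.

Step 3
Reactants: 4 silyl ether alkyne
Product: 6 (R)-4-[(1S,3E)-1-(TBSO)-4-iodo-3-methylbut-3-en-1-yl]-2,2-dimethyl-1,3-dioxolane, via alkenyldimethylalane 5 (not isolated)
Conditions: Me3Al, Cp2ZrCl2 (cat.), CH2Cl2, 0 °C to rt; then I2, THF, −30 °C
Reagents that add atoms: trimethylaluminium, C[Al](C)C; iodine, [I][I]
Why: Negishi zirconium-catalysed carboalumination is a syn, regioselective methyl-metalation of a terminal alkyne (methyl to the internal carbon), and iodinolysis of the C–Al bond with retention should give the E-configured C1=C10 unit bearing C14.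

Step 4
Reactants: 6 alkenyl iodide; 7 (4-iodobut-1-yn-1-yl)trimethylsilane
Product: 9 (R)-4-[(1S,3E)-1-(TBSO)-3-methyl-8-(trimethylsilyl)oct-3-en-7-yn-1-yl]-2,2-dimethyl-1,3-dioxolane, via zinc reagent 8 (not isolated)
Conditions: 7, Zn dust, LiCl, THF, 40 °C; then 6, Pd(PPh3)4 (cat.), THF, rt to 50 °C
Reagents that add atoms: none
Why: Negishi coupling of an alkenyl iodide with a homopropargylic alkylzinc iodide forms the C1–C2 bond with retention of alkene geometry; silyl ether, acetal and silylalkyne are inert to the organozinc.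

Step 5
Reactants: 9 silylated enyne
Product: 10 (R)-4-[(1S,3E)-1-(TBSO)-3-methyloct-3-en-7-yn-1-yl]-2,2-dimethyl-1,3-dioxolane
Conditions: K2CO3 (cat.), MeOH, rt
Reagents that add atoms: none
Why: Carbonate-catalysed methanolysis cleaves only the acetylenic C–Si bond; the O-silyl ether and the acetal are stable.

Step 6
Reactants: 10 terminal enyne
Product: 12 (R)-4-[(1S,3E,7E)-1-(TBSO)-8-iodo-3,7-dimethylocta-3,7-dien-1-yl]-2,2-dimethyl-1,3-dioxolane, via dienyldimethylalane 11 (not isolated)
Conditions: Me3Al, Cp2ZrCl2 (cat.), CH2Cl2, 0 °C to rt; then I2, THF, −30 °C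
Reagents that add atoms: trimethylaluminium, C[Al](C)C; iodine, [I][I]
Why: A second syn carboalumination–iodination converts the terminal alkyne into the E-configured 1-iodo-2-methylalkene (future C5=C4 bearing C15); the trisubstituted alkene does not carbometalate.

Step 7
Reactants: 12 dienyl iodide acetonide
Product: 13 (2R,3S,5E,9E)-3-(TBSO)-10-iodo-5,9-dimethyldeca-5,9-diene-1,2-diol
Conditions: PPTS (cat.), MeOH, 45 °C
Reagents that add atoms: none
Why: Acid-catalysed transketalisation to methanol removes the terminal isopropylidene group much faster than the hindered secondary TBS ether is methanolysed.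

Step 8
Reactants: 13 diol
Product: 14 (4R)-4-[(1S,3E,7E)-1-(TBSO)-8-iodo-3,7-dimethylocta-3,7-dien-1-yl]-2-(4-methoxyphenyl)-1,3-dioxolane (both epimers at the acetal carbon)
Conditions: 4-MeOC6H4CH(OMe)2, PPTS (cat.), CH2Cl2, rt
Reagents that add atoms: 4-methoxybenzaldehyde dimethyl acetal, COC(OC)c1ccc(OC)cc1
Why: Acid-catalysed acetal exchange on the 1,2-diol gives the five-membered 4-methoxybenzylidene acetal; its new centre does not matter because it is destroyed in step 9.

Step 9
Reactants: 14 benzylidene acetal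
Product: 15 (2R,3S,5E,9E)-3-(TBSO)-10-iodo-2-[(4-methoxybenzyl)oxy]-5,9-dimethyldeca-5,9-dien-1-ol
Conditions: i-Bu2AlH, CH2Cl2, −78 to −20 °C
Reagents that add atoms: none
Why: Regioselective reductive acetal opening, in which the aluminium hydride coordinates the less hindered primary oxygen and delivers hydride to the acetal carbon, leaving the PMB ether on O7 and freeing the C6 primary alcohol.

Step 10
Reactants: 15 primary alcohol
Product: 16 (2S,3S,5E,9E)-3-(TBSO)-10-iodo-2-[(4-methoxybenzyl)oxy]-5,9-dimethyldeca-5,9-dienal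
Conditions: Dess–Martin periodinane, CH2Cl2, 0 °C to rt
Reagents that add atoms: none
Why: Dess–Martin oxidation gives the aldehyde under near-neutral conditions that should not epimerise the α-alkoxy centre C7 or affect the alkenyl iodide.

Step 11
Reactants: 16 iodo aldehyde
Product: 17 (1R,2E,6E,9S,10R)-9-(TBSO)-10-[(4-methoxybenzyl)oxy]-3,7-dimethylcyclodeca-2,6-dien-1-ol (C6 carbinol; O6, O7, O8 on one face)
Conditions: CrCl2 (excess), NiCl2 (cat.), DMSO, rt, slow addition at high dilution
Reagents that add atoms: none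
Why: Nozaki–Hiyama–Kishi reaction, in which the nickel-catalysed alkenylchromium species adds chemoselectively to the aldehyde to close the ten-membered carbocycle at C5–C6 with retention of the E-alkene, the C6 carbinol being expected from Felkin–Anh attack anti to the C7 alkoxy group.

Step 12
Reactants: 17 macrocyclic allylic alcohol
Product: 18 (1R,2E,6E,9S,10S)-9-(TBSO)-10-[(4-methoxybenzyl)oxy]-3,7-dimethyl-1-(triethylsilyloxy)cyclodeca-2,6-diene
Conditions: TESOTf, 2,6-lutidine, CH2Cl2, −78 °C
Reagents that add atoms: triethylsilyl triflate, CC[Si](CC)(CC)OS(=O)(=O)C(F)(F)F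
Why: Silylation of the hindered secondary allylic alcohol with a silyl triflate; the TES group is chosen because it can later be removed in the presence of TBS ethers.

Step 13
Reactants: 18 PMB ether
Product: 19 (1S,2R,3E,7E,10S)-10-(TBSO)-4,8-dimethyl-2-(triethylsilyloxy)cyclodeca-3,7-dien-1-ol
Conditions: DDQ, CH2Cl2/pH 7 buffer, 0 °C
Reagents that add atoms: none
Why: Oxidative cleavage of the electron-rich PMB ether by DDQ (hydride abstraction, then hydrolysis of the oxocarbenium ion) is orthogonal to silyl ethers and to isolated trisubstituted alkenes.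

Step 14
Reactants: 19 C7 alcohol
Product: 20 (2R,3E,7E,10S)-10-(TBSO)-4,8-dimethyl-2-(triethylsilyloxy)cyclodeca-3,7-dien-1-one
Conditions: Dess–Martin periodinane, CH2Cl2, rt
Reagents that add atoms: none
Why: Dess–Martin oxidation of the hindered secondary alcohol gives the α,α'-bis(silyloxy) ketone without base, so the epimerisable C6 and C8 centres should be preserved while the C7 centre is deliberately removed.

Step 15
Reactants: 21 methyl 3-hydroxypropanoate
Product: 22 methyl 3-[(tert-butyldimethylsilyl)oxy]propanoate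
Conditions: TBSCl, imidazole, DMF, rt
Reagents that add atoms: tert-butyldimethylsilyl chloride, CC(C)(C)[Si](C)(C)Cl
Why: Standard silylation of a primary alcohol.

Step 16
Reactants: 20 macrocyclic ketone; 22 silyloxy ester
Product: 24 methyl 3-(TBSO)-2-[(2R,3E,7E,10S)-10-(TBSO)-1-hydroxy-4,8-dimethyl-2-(triethylsilyloxy)cyclodeca-3,7-dien-1-yl]propanoate (mixture at C7 and C11), via lithium ester enolate 23 (not isolated)
Conditions: LiN(i-Pr)2, THF, −78 °C (22 to 23); then 20, −78 °C; AcOH quench at −78 °C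
Reagents that add atoms: none
Why: Aldol addition of a preformed lithium ester enolate to the electrophilic α,α'-dioxygenated ketone should form the C7–C11 bond faster than enolisation at −78 °C, and the two new centres need no control because both become sp2 in step 18.

Step 17
Reactants: 24 aldol adduct
Product: 26 (6R,8S)-7-hydroxy-8,13-bis(TBSO)germacra-1(10)E,4E-dien-12,6-olide (mixture at C7 and C11), via hydroxy ester 25 (not isolated)
Conditions: PPTS (cat.), MeOH/CH2Cl2, 0 °C to rt
Reagents that add atoms: none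
Why: Mild acidic methanolysis cleaves the triethylsilyl ether much faster than the TBS ethers, and the freed C6 hydroxyl should close the five-membered lactone on the methyl ester (5-exo-trig transesterification).

Step 18
Reactants: 26 β-hydroxy lactone
Product: 27 (6R,8S)-8,13-bis(TBSO)germacra-1(10)E,4E,7(11)-trien-12,6-olide
Conditions: SOCl2, pyridine, CH2Cl2, −20 to 0 °C
Reagents that add atoms: none
Why: Classical dehydration of a tertiary β-hydroxy lactone through its chlorosulfite, in which pyridine removes the acidic C11 hydrogen so that both diastereomers converge on the conjugated C7=C11 butenolide, pyridine being too weak a base to deprotonate C6.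

Step 19
Reactants: 27 trienolide
Product: 29 (1R,4R,5R,6S,8S,10R)-1,10:4,5-diepoxy-8,13-bis(TBSO)germacr-7(11)-en-12,6-olide, via 1,10-monoepoxide 28 (not isolated)
Conditions: dimethyldioxirane (acetone solution, 2.5 equiv), CH2Cl2, −20 to 0 °C
Reagents that add atoms: dimethyldioxirane, CC1(C)OO1
Why: Dimethyldioxirane epoxidises both electron-rich trisubstituted ring alkenes (not the electron-poor butenolide alkene) from the outer face of the crown conformer of the E,E-cyclodecadiene with both ring methyls on one face, and at C4=C5 allylic strain from the C4 methyl keeps H-6 in the alkene plane so the exposed face is the one flanked by the lactone oxygen, which should give the 1R,10R and 4R,5R trans-oxiranes under neutral conditions that avoid transannular cyclisation.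

Step 20
Reactants: 29 diepoxy butenolide
Product: 31 (1S,4R,5E,8S,10R)-1,4-epoxy-10-hydroxy-8,13-bis(TBSO)germacra-5,7(11)-dien-12,6-olide, via C4 alkoxide 30 (not isolated)
Conditions: DBU, MeCN, 0 °C to rt
Reagents that add atoms: none
Why: DBU reversibly removes H-6, the γ-hydrogen of the butenolide and the only proton acidic enough for an amidine, to give the 2-oxidofuran dienolate, whose C6 terminus expels the adjacent C5–O bond (vinylogous E1cB) so that the C5=C6 alkene forms and the former oxirane oxygen stays on C4 with its configuration untouched. That oxygen (as the alkoxide–amidinium pair, or as the alcohol after proton return) sits across the ring from C1 and opens the 1,10-oxirane by backside attack in a 5-exo-tet closure, forming the O–C1 bond of the tetrahydrofuran and releasing the C10 hydroxyl. The closest known reaction type is the base- or silica-induced isomerisation of 4,5-epoxy-7(11)-en-6,12-olides to 1,4-oxygen-bridged 5-en-olides, joined to the ordinary cyclisation of a γ,δ-epoxy alcohol. C1 is the only centre newly configured and it is set by SN2 inversion (1R to 1S), while C4 and C10 keep what the epoxidations gave and C5 and C6 become sp2. The step needs attack at C1 and not at C10 (secured by the five-membered exo mode at the less substituted oxirane carbon), the C5=C6 geometry with C4 and C7 cis (the only one the bridged ring can hold), and no loss of the C13 oxygen or of C8 integrity (a siloxy group is a far poorer leaving group than a strained oxirane, and H-8 is not acidic enough for DBU).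

Step 21
Reactants: 31 bis-silyl ether
Product: 32 (1S,4R,5E,8S,10R)-1,4-epoxy-8,10,13-trihydroxygermacra-5,7(11)-dien-12,6-olide
Conditions: HF·pyridine, pyridine, THF, 0 °C to rt
Reagents that add atoms: none
Why: Pyridine-buffered HF cleaves both silyl ethers without the basic conditions that could isomerise the dienyl lactone; the tertiary C10 alcohol and the enol lactone should be tolerated.

Step 22
Reactants: 32 triol
Product: 33 (1S,4R,5E,8S,10R)-13-acetoxy-1,4-epoxy-8,10-dihydroxygermacra-5,7(11)-dien-12,6-olide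
Conditions: AcCl, 2,4,6-collidine, CH2Cl2, −78 °C
Reagents that add atoms: acetyl chloride, CC(Cl)=O
Why: Acetyl chloride with the hindered base 2,4,6-collidine at −78 °C acetylates a primary alcohol far faster than the hindered secondary C8 or the tertiary C10 hydroxyl (kinetic chemoselective acylation).

Step 23
Reactants: 34 methyl (S)-2-methyloxirane-2-carboxylate
Product: 35 potassium (S)-2-methyloxirane-2-carboxylate
Conditions: KOH (1 equiv), MeOH, 0 °C; evaporation
Reagents that add atoms: potassium hydroxide, [K+].[OH-]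
Why: Cold saponification of a glycidic ester with one equivalent of hydroxide gives the stable potassium glycidate; the quaternary α-carbon cannot epimerise.

Step 24
Reactants: 33 C8 alcohol; 35 potassium glycidate
Product: 37 target CNP0142137.1, via mixed anhydride 36 (not isolated)
Conditions: 2,4,6-trichlorobenzoyl chloride, THF, rt (35 to 36); then 33, DMAP, toluene, rt
Reagents that add atoms: none
Why: Yamaguchi esterification, in which the mixed 2,4,6-trichlorobenzoic anhydride activated by DMAP acylates the hindered secondary C8 alcohol while the tertiary C10 alcohol does not react, and the acid's quaternary stereocentre is retained.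

**Compound list**

1 | (R)-2,2-dimethyl-1,3-dioxolane-4-carbaldehyde ((R)-glyceraldehyde acetonide) | CC1(C)OC[C@H](C=O)O1 | starting material
2 | propargyl bromide (3-bromoprop-1-yne) | BrCC#C | starting material
3 | (S)-1-[(R)-2,2-dimethyl-1,3-dioxolan-4-yl]but-3-yn-1-ol | C#CC[C@H](O)[C@H]1COC(C)(C)O1 | intermediate
4 | tert-butyl{[(S)-1-[(R)-2,2-dimethyl-1,3-dioxolan-4-yl]but-3-yn-1-yl]oxy}dimethylsilane | C#CC[C@H](O[Si](C)(C)C(C)(C)C)[C@H]1COC(C)(C)O1 | intermediate
5 | [(1E,4S)-4-(TBSO)-4-[(R)-2,2-dimethyl-1,3-dioxolan-4-yl]-2-methylbut-1-en-1-yl]dimethylalane | C[Al](C)/C=C(C)/C[C@H](O[Si](C)(C)C(C)(C)C)[C@H]1COC(C)(C)O1 | intermediate (not isolated)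
6 | (R)-4-[(1S,3E)-1-(TBSO)-4-iodo-3-methylbut-3-en-1-yl]-2,2-dimethyl-1,3-dioxolane | I/C=C(C)/C[C@H](O[Si](C)(C)C(C)(C)C)[C@H]1COC(C)(C)O1 | intermediate
7 | (4-iodobut-1-yn-1-yl)trimethylsilane | C[Si](C)(C)C#CCCI | starting material
8 | [4-(trimethylsilyl)but-3-yn-1-yl]zinc iodide | C[Si](C)(C)C#CCC[Zn]I | intermediate (not isolated)
9 | (R)-4-[(1S,3E)-1-(TBSO)-3-methyl-8-(trimethylsilyl)oct-3-en-7-yn-1-yl]-2,2-dimethyl-1,3-dioxolane | C[Si](C)(C)C#CCC/C=C(C)/C[C@H](O[Si](C)(C)C(C)(C)C)[C@H]1COC(C)(C)O1 | intermediate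
10 | (R)-4-[(1S,3E)-1-(TBSO)-3-methyloct-3-en-7-yn-1-yl]-2,2-dimethyl-1,3-dioxolane | C#CCC/C=C(C)/C[C@H](O[Si](C)(C)C(C)(C)C)[C@H]1COC(C)(C)O1 | intermediate
11 | [(1E,5E,8S)-8-(TBSO)-8-[(R)-2,2-dimethyl-1,3-dioxolan-4-yl]-2,6-dimethylocta-1,5-dien-1-yl]dimethylalane | C[Al](C)/C=C(C)/CC/C=C(C)/C[C@H](O[Si](C)(C)C(C)(C)C)[C@H]1COC(C)(C)O1 | intermediate (not isolated)
12 | (R)-4-[(1S,3E,7E)-1-(TBSO)-8-iodo-3,7-dimethylocta-3,7-dien-1-yl]-2,2-dimethyl-1,3-dioxolane | I/C=C(C)/CC/C=C(C)/C[C@H](O[Si](C)(C)C(C)(C)C)[C@H]1COC(C)(C)O1 | intermediate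
13 | (2R,3S,5E,9E)-3-(TBSO)-10-iodo-5,9-dimethyldeca-5,9-diene-1,2-diol | I/C=C(C)/CC/C=C(C)/C[C@H](O[Si](C)(C)C(C)(C)C)[C@H](O)CO | intermediate
14 | (4R)-4-[(1S,3E,7E)-1-(TBSO)-8-iodo-3,7-dimethylocta-3,7-dien-1-yl]-2-(4-methoxyphenyl)-1,3-dioxolane (both epimers at the acetal carbon) | I/C=C(C)/CC/C=C(C)/C[C@H](O[Si](C)(C)C(C)(C)C)[C@H]1COC(c2ccc(OC)cc2)O1 | intermediate
15 | (2R,3S,5E,9E)-3-(TBSO)-10-iodo-2-[(4-methoxybenzyl)oxy]-5,9-dimethyldeca-5,9-dien-1-ol | I/C=C(C)/CC/C=C(C)/C[C@H](O[Si](C)(C)C(C)(C)C)[C@H](OCc1ccc(OC)cc1)CO | intermediate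
16 | (2S,3S,5E,9E)-3-(TBSO)-10-iodo-2-[(4-methoxybenzyl)oxy]-5,9-dimethyldeca-5,9-dienal | I/C=C(C)/CC/C=C(C)/C[C@H](O[Si](C)(C)C(C)(C)C)[C@H](OCc1ccc(OC)cc1)C=O | intermediate
17 | (1R,2E,6E,9S,10R)-9-(TBSO)-10-[(4-methoxybenzyl)oxy]-3,7-dimethylcyclodeca-2,6-dien-1-ol | O[C@@H]1/C=C(C)/CC/C=C(C)/C[C@H](O[Si](C)(C)C(C)(C)C)[C@@H]1OCc2ccc(OC)cc2 | intermediate
18 | (1R,2E,6E,9S,10S)-9-(TBSO)-10-[(4-methoxybenzyl)oxy]-3,7-dimethyl-1-(triethylsilyloxy)cyclodeca-2,6-diene | CC[Si](CC)(CC)O[C@@H]1/C=C(C)/CC/C=C(C)/C[C@H](O[Si](C)(C)C(C)(C)C)[C@@H]1OCc2ccc(OC)cc2 | intermediate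
19 | (1S,2R,3E,7E,10S)-10-(TBSO)-4,8-dimethyl-2-(triethylsilyloxy)cyclodeca-3,7-dien-1-ol | CC[Si](CC)(CC)O[C@@H]1/C=C(C)/CC/C=C(C)/C[C@H](O[Si](C)(C)C(C)(C)C)[C@@H]1O | intermediate
20 | (2R,3E,7E,10S)-10-(TBSO)-4,8-dimethyl-2-(triethylsilyloxy)cyclodeca-3,7-dien-1-one | CC[Si](CC)(CC)O[C@@H]1/C=C(C)/CC/C=C(C)/C[C@H](O[Si](C)(C)C(C)(C)C)C1=O | intermediate
21 | methyl 3-hydroxypropanoate | COC(=O)CCO | starting material
22 | methyl 3-[(tert-butyldimethylsilyl)oxy]propanoate | COC(=O)CCO[Si](C)(C)C(C)(C)C | intermediate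
23 | lithium enolate of 22 | [Li+].COC([O-])=CCO[Si](C)(C)C(C)(C)C | intermediate (not isolated)
24 | methyl 3-(TBSO)-2-[(2R,3E,7E,10S)-10-(TBSO)-1-hydroxy-4,8-dimethyl-2-(triethylsilyloxy)cyclodeca-3,7-dien-1-yl]propanoate (mixture at C7 and C11) | CC[Si](CC)(CC)O[C@@H]1/C=C(C)/CC/C=C(C)/C[C@H](O[Si](C)(C)C(C)(C)C)C1(O)C(CO[Si](C)(C)C(C)(C)C)C(=O)OC | intermediate
25 | methyl 3-(TBSO)-2-[(2R,3E,7E,10S)-10-(TBSO)-1,2-dihydroxy-4,8-dimethylcyclodeca-3,7-dien-1-yl]propanoate (mixture at C7 and C11) | O[C@@H]1/C=C(C)/CC/C=C(C)/C[C@H](O[Si](C)(C)C(C)(C)C)C1(O)C(CO[Si](C)(C)C(C)(C)C)C(=O)OC | intermediate (not isolated)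
26 | (6R,8S)-7-hydroxy-8,13-bis(TBSO)germacra-1(10)E,4E-dien-12,6-olide (mixture at C7 and C11) | O=C1O[C@@H]2/C=C(C)/CC/C=C(C)/C[C@H](O[Si](C)(C)C(C)(C)C)C2(O)C1CO[Si](C)(C)C(C)(C)C | intermediate
27 | (6R,8S)-8,13-bis(TBSO)germacra-1(10)E,4E,7(11)-trien-12,6-olide | O=C1O[C@@H]2/C=C(C)/CC/C=C(C)/C[C@H](O[Si](C)(C)C(C)(C)C)C2=C1CO[Si](C)(C)C(C)(C)C | intermediate
28 | (1R,6R,8S,10R)-1,10-epoxy-8,13-bis(TBSO)germacra-4E,7(11)-dien-12,6-olide | CC(C)(C)[Si](C)(C)OCC1=C2[C@@H](/C=C(C)/CC[C@H]3O[C@]3(C)C[C@@H]2O[Si](C)(C)C(C)(C)C)OC1=O | intermediate (not isolated)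
29 | (1R,4R,5R,6S,8S,10R)-1,10:4,5-diepoxy-8,13-bis(TBSO)germacr-7(11)-en-12,6-olide | CC(C)(C)[Si](C)(C)OCC1=C2[C@@H]([C@H]3O[C@]3(C)CC[C@H]4O[C@]4(C)C[C@@H]2O[Si](C)(C)C(C)(C)C)OC1=O | intermediate
30 | C4 alkoxide of (1R,4R,5E,8S,10R)-1,10-epoxy-4-hydroxy-8,13-bis(TBSO)germacra-5,7(11)-dien-12,6-olide (DBU-H+ counter-ion) | CC(C)(C)[Si](C)(C)OCC1=C2/C(=C\[C@](C)([O-])CC[C@H]3O[C@]3(C)C[C@@H]2O[Si](C)(C)C(C)(C)C)OC1=O | intermediate (not isolated)
31 | (1S,4R,5E,8S,10R)-1,4-epoxy-10-hydroxy-8,13-bis(TBSO)germacra-5,7(11)-dien-12,6-olide | CC(C)(C)[Si](C)(C)OCC1=C2/C(=C\[C@@]3(C)CC[C@H](O3)[C@](C)(O)C[C@@H]2O[Si](C)(C)C(C)(C)C)OC1=O | intermediate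
32 | (1S,4R,5E,8S,10R)-1,4-epoxy-8,10,13-trihydroxygermacra-5,7(11)-dien-12,6-olide | OCC1=C2/C(=C\[C@@]3(C)CC[C@H](O3)[C@](C)(O)C[C@@H]2O)OC1=O | intermediate
33 | (1S,4R,5E,8S,10R)-13-acetoxy-1,4-epoxy-8,10-dihydroxygermacra-5,7(11)-dien-12,6-olide | CC(=O)OCC1=C2/C(=C\[C@@]3(C)CC[C@H](O3)[C@](C)(O)C[C@@H]2O)OC1=O | intermediate
34 | methyl (S)-2-methyloxirane-2-carboxylate (methyl (S)-2-methylglycidate) | COC(=O)[C@]1(C)CO1 | starting material
35 | potassium (S)-2-methyloxirane-2-carboxylate | [K+].[O-]C(=O)[C@]1(C)CO1 | intermediate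
36 | (S)-2-methyloxirane-2-carboxylic 2,4,6-trichlorobenzoic anhydride | O=C(OC(=O)[C@]1(C)CO1)c1c(Cl)cc(Cl)cc1Cl | intermediate (not isolated)
37 | (1S,4R,5E,8S,10R)-13-acetoxy-1,4-epoxy-10-hydroxy-8-[(S)-2-methyloxirane-2-carbonyloxy]germacra-5,7(11)-dien-12,6-olide (CNP0142137.1) | CC(=O)OCC1=C2/C(=C\[C@@]3(C)CC[C@H](O3)[C@](C)(O)C[C@@H]2OC(=O)[C@]2(C)CO2)OC1=O | target

**Step count and risks**

Total step count: 24 (22 in the main line, plus steps 15 and 23 for reagents 22 and 35). Longest linear sequence: 22 steps (steps 1–14, 16–22 and 24, from 1).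

The three steps most likely to fail:

Step 19. The oxidant may attack the wrong face of the C1=C10 alkene if ring conformers other than the crown are populated, which would give a diepoxide diastereomer with C1 and C10 mismatched to C8. The fallback sets this oxirane by reagent control before the butenolide exists. It starts from hydroxy lactone 26, which is epoxidised at C1=C10 alone with the D-fructose-derived Shi ketone (KHSO5, K2CO3 buffer, Bu4NHSO4, MeCN/dimethoxymethane/water, 0 °C); the C4=C5 alkene is deactivated by the allylic lactone oxygen. This should give (1R,6R,8S,10R)-1,10-epoxy-7-hydroxy-8,13-bis(TBSO)germacr-4E-en-12,6-olide F1. Dehydration of F1 with Martin sulfurane (CH2Cl2, 0 °C, neutral) leads to monoepoxide 28, here isolated. One equivalent of dimethyldioxirane then epoxidises C4=C5 under control of C6, and the route is rejoined at 29.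

Step 11. The chromium-mediated ring closure may show poor facial selectivity at C6, since the ring-forming transition state can override the Felkin–Anh preference. The fallback sets C6 after the ring is closed. It starts from the C6-epimer mixture of 17, which is oxidised with Dess–Martin periodinane to the macrocyclic enone (2E,6E,9S,10S)-9-(TBSO)-10-[(4-methoxybenzyl)oxy]-3,7-dimethylcyclodeca-2,6-dien-1-one F2. Reduction of F2 with Zn(BH4)2 in Et2O at −30 °C goes through the chelate between the C6 carbonyl and the C7 PMB ether and should give the 6,7-anti alcohol, which returns to the route at 17 as one epimer.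

Step 20. The cascade may stall after the first event, because the C4 alkoxide is protonated by the amidinium ion faster than it closes the ether ring. The fallback separates the two events. It starts from 29, which with Et3N in CH2Cl2 should undergo only the E1cB opening to give the alcohol (1R,4R,5E,8S,10R)-1,10-epoxy-4-hydroxy-8,13-bis(TBSO)germacra-5,7(11)-dien-12,6-olide F3. Treatment of F3 with NaH in THF at 0 °C forms the sodium alkoxide, which closes the tetrahydrofuran by the classical 5-exo opening of a γ,δ-epoxy alcohol at the less substituted carbon, returning to the route at 31.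

Further compounds
F1 | step 19 | (1R,6R,8S,10R)-1,10-epoxy-7-hydroxy-8,13-bis(TBSO)germacr-4E-en-12,6-olide (mixture at C7 and C11) | O=C1O[C@@H]2/C=C(C)/CC[C@H]3O[C@]3(C)C[C@H](O[Si](C)(C)C(C)(C)C)C2(O)C1CO[Si](C)(C)C(C)(C)C
F2 | step 11 | (2E,6E,9S,10S)-9-(TBSO)-10-[(4-methoxybenzyl)oxy]-3,7-dimethylcyclodeca-2,6-dien-1-one | O=C1/C=C(C)/CC/C=C(C)/C[C@H](O[Si](C)(C)C(C)(C)C)[C@@H]1OCc2ccc(OC)cc2
F3 | step 20 | (1R,4R,5E,8S,10R)-1,10-epoxy-4-hydroxy-8,13-bis(TBSO)germacra-5,7(11)-dien-12,6-olide | CC(C)(C)[Si](C)(C)OCC1=C2/C(=C\[C@](C)(O)CC[C@H]3O[C@]3(C)C[C@@H]2O[Si](C)(C)C(C)(C)C)OC1=O
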